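The runs come from a simulation with constants of no real substance; noise was put on by code.

- No constants are known yet, so start from the charges, which give a scale without any rate.

the same everywhere: partner 1.05 M; free catalyst 0.50 mM

| flask | starting material | second substrate | temperature | remark | time |
|---|---|---|---|---|---|
| Saturday's | 1 M | 1 M | 90 °C | the very flask that is asked about, followed so far |  |
| Thursday's | 1 M | 1 M | 96 °C | run made earlier |  |
| flask | 1.0 M | 1.00 M | 90 °C |  | 30 h |

- Saturday's (time / h: target / %): 1.33: 26.6; 3.00: 41.6; 8.00: 59.6; 20.0: 68.6
- Thursday's (time / h: target / %): 1.33: 34.8; 3.00: 47.2; 8.00: 64.7; 20.0: 71.3

(scatter of a reading: 1 percentage point)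

- ash: at 30 h take out 90% of the target then present, then wait 30 h
- elm: at 30 h raise the temperature by 25 K, then wait 30 h
- birch: change nothing and wait 30 h more
- maple: at 30 h add free catalyst, 100% of the amount charged, then wait 30 h

- what is taken out of target is counted as made
- reactions considered so far: second substrate + partner + free catalyst -> free catalyst + second product; 2 free catalyst -> spent catalyst B; second substrate + free catalyst -> spent catalyst A; starting material + partner + free catalyst -> free catalyst + target
- additions bring no volume worth counting

- target, in percent of the starting material first charged, at 30 h
- what to do for the largest gain in target; "none" if nothing gains more than 2 percentage points (ash / elm / birch / maple / none)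
- target present, with what was taken out counted in, in percent of the starting material first charged, after ash
- target present, with what was taken out counted in, in percent of the starting material first charged, after elm

- Compare the charges first. Partner, at 1.05 M, is less than the 2.00 M of starting material and second substrate together, so treat it as the limiting reagent of the pair.
- Take the symmetric case as zero. If both substrates drew partner in step with their charges and all the partner charged were used, each would convert partner charged over both charges taken together: 52.5%. Call this the even line.
- Read Saturday's run against it. Its target reading is 68.6% at 20.0 h, 16 percentage points above the line, so read starting material as the stronger taker of partner.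
- Reckon the time to wait. In Saturday's run, the mean rate fell 4.80-fold from the span ending at 8.00 h to the one ending at 20.0 h.
- Carry that last span's 9 points over the remaining 10.0 h at a rate lower by that factor. My figure for 30 h is 70.2%.
- Do not plan on heat. At 1.33 h, Thursday's run leads Saturday's by 8.2 points, but at 20.0 h by 2.7 points.
- Charge free catalyst at 30 h, and expect a modest gain. The even line does not show how much partner is left.
- The forecast gives 71%, within 1 point of mine, then 73% after ash and 74% after elm. It picks maple: “Fresh catalyst is the only move that restores rate”.
- The flask gives 71.2% at 30 h, 72.9% after ash and 73.1% after elm. The best option is maple, which gains 5 points against 1.9 points for elm.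

    second substrate + partner + free catalyst → free catalyst + second product (k = 2.11 L² mol⁻² min⁻¹, Ea = 58.0 kJ mol⁻¹)
    2 free catalyst → spent catalyst B (k = 0.310 L mol⁻¹ min⁻¹, Ea = 56.0 kJ mol⁻¹)
    second substrate + free catalyst → spent catalyst A (k = 0.00105 L mol⁻¹ min⁻¹, Ea = 71.0 kJ mol⁻¹)
    starting material + partner + free catalyst → free catalyst + target (k = 9.47 L² mol⁻² min⁻¹, Ea = 63.0 kJ mol⁻¹)
    (constants at 90 °C)

- At 30.0 h this flask holds partner at 9.11% of its charge, and that depletion is the main reason the target stops short: without it the target reaches 98.7%, not 71.2%. The target in this flask stands at 1.36 times the even line of 52.5%. Apply that lift to the flask charged with 0.42 M of partner. Its even line is 21.0%, so the lift gives 28.6%. That flask gives 32.3% at 30.0 h, with partner at 3.33% of its charge.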